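**Plan**
1. Ring labels: A is the benzo ring of the chroman, C its dihydropyran ring (O1, C2, C3, C4), B the pendant arene (C1′–C6′), and D the dimethylpyran on B. The retrosynthesis first cuts the two phenol O–MOM bonds and then the C3–C1′ bond. This gives an achiral 7-O-MOM-8-prenyl-2H-chromene (A/C) and a 6-iodo-5-O-MOM-2,2-dimethylchromene (B/D).
2. Enabling feature: C3 is the homobenzylic carbon of ring C. At the C3=C4 alkene level an arylpalladium species puts the aryl group on C3 and palladium on benzylic C4. The only β-hydrogen (H3) is then held anti to palladium by the six-membered ring, so the stranded C4–Pd bond is reduced by formate and no activating group has to be removed later.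
3. Rings A/C, forward: resorcinol undergoes two OMOM-directed lithiations (C8 prenyl, then the formyl carbon that becomes C4). Chelation-controlled release of the phenol that becomes O1 follows, and a vinylphosphonium annulation closes ring C.
4. Rings B/D, forward: ring D is closed first on cyclohexane-1,3-dione. Ring B is carried as the cyclohexenone and aromatised afterwards, which fixes the 2′-OH/3′,4′-pyran pattern without regioisomers. An OMOM-directed lithiation then puts iodine on C1′.
5. Stereochemistry: the single stereocenter C3 (S) is created in the coupling itself, by the chiral bisphosphine on palladium during migratory insertion (aryl to the Re face of C3). The final deprotection does not touch it.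

Key step: step 11

Assumption: the sense of induction of the ligand in the new coupling cannot be derived from precedent. The route is written for the SEGPHOS antipode that delivers the aryl group to the Re face of C3, and the first experiment shows which one that is.

**Step 1**
Reactants: 1 resorcinol
Product: 2 1,3-bis(methoxymethoxy)benzene
Conditions: MOMCl (2.4 equiv), K2CO3, acetone, reflux
Reagents that add atoms: chloromethyl methyl ether, COCCl
Why: Double Williamson-type O-alkylation of the phenols; the MOM acetal is chosen because it directs both later lithiations on this ring and leaves in one final operation.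

**Step 2**
Reactants: 2 1,3-bis(methoxymethoxy)benzene
Product: 4 1,3-bis(methoxymethoxy)-2-(3-methylbut-2-enyl)benzene, via aryllithium 3 (not isolated)
Conditions: n-BuLi, THF, 0 °C to rt; then prenyl bromide, −78 °C to rt
Reagents that add atoms: 1-bromo-3-methylbut-2-ene, CC(C)=CCBr; n-butyllithium, [Li]CCCC (lithium of 3 only)
Why: Directed ortho-metalation takes place at C2, the position flanked and chelated by both OMOM groups, and the aryllithium is alkylated by the primary allylic bromide in an SN2 reaction that keeps the prenyl (not the reverse-prenyl) connectivity.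

**Step 3**
Reactants: 4 1,3-bis(methoxymethoxy)-2-(3-methylbut-2-enyl)benzene
Product: 6 2,4-bis(methoxymethoxy)-3-(3-methylbut-2-enyl)benzaldehyde, via aryllithium 5 (not isolated)
Conditions: n-BuLi, TMEDA, THF, −20 to 0 °C; DMF, −78 °C to rt; H2O
Reagents that add atoms: N,N-dimethylformamide, CN(C)C=O; n-butyllithium, [Li]CCCC (lithium of 5 only)
Why: A second directed ortho-metalation can only go to a position ortho to an OMOM group (both such positions are equivalent by symmetry), complex-induced proximity favouring ring over benzylic-allylic deprotonation, and DMF formylation installs the carbon that becomes C4.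

**Step 4**
Reactants: 6 2,4-bis(methoxymethoxy)-3-(3-methylbut-2-enyl)benzaldehyde
Product: 8 2-hydroxy-4-(methoxymethoxy)-3-(3-methylbut-2-enyl)benzaldehyde, via bromomagnesium phenoxide 7 (not isolated)
Conditions: MgBr2·OEt2 (1.5 equiv), Et2O–toluene, 0 °C to rt; then H2O
Reagents that add atoms: magnesium bromide diethyl etherate, [Mg+2].[Br-].[Br-].CCOCC (magnesium and bromine of 7 only)
Why: Chelation-directed Lewis-acid cleavage of an aryl acetal: magnesium is held between the formyl oxygen and the ortho aryl oxygen in a six-membered chelate, so bromide removes only that MOM group, while the para acetal, the aldehyde and the prenyl alkene are left alone.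

**Step 5**
Reactants: 8 2-hydroxy-4-(methoxymethoxy)-3-(3-methylbut-2-enyl)benzaldehyde
Product: 11 7-(methoxymethoxy)-8-(3-methylbut-2-enyl)-2H-chromene, via sodium phenoxide 9 (not isolated), via phosphonium ylide 10 (not isolated)
Conditions: NaH, THF, 0 °C; then vinyltriphenylphosphonium bromide, THF–DMF, 65 °C
Reagents that add atoms: vinyltriphenylphosphonium bromide, C=C[P+](c1ccccc1)(c1ccccc1)c1ccccc1.[Br-]; sodium hydride, [Na+].[H-] (sodium of 9 only)
Why: Schweizer chromene synthesis: oxa-Michael addition of the phenoxide to the vinylphosphonium salt gives the ylide, whose intramolecular Wittig reaction with the formyl group closes ring C and leaves the C3=C4 alkene exactly where the coupling needs it.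

**Step 6**
Reactants: 12 cyclohexane-1,3-dione; 13 3-methylbut-2-enal
Product: 15 2,2-dimethyl-7,8-dihydro-2H-chromen-5(6H)-one, via oxatriene 14 (not isolated)
Conditions: ethylenediammonium diacetate (10 mol %), MeOH, rt to 50 °C
Reagents that add atoms: none
Why: Knoevenagel condensation followed by oxa-6π electrocyclisation of the 1-oxatriene (formal [3+3] annulation) closes ring D on the central carbon of the dione, so the later C3′/C4′ fusion pattern is fixed without regioisomers.

**Step 7**
Reactants: 15 2,2-dimethyl-7,8-dihydro-2H-chromen-5(6H)-one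
Product: 17 2,2-dimethyl-6-(phenylselanyl)-7,8-dihydro-2H-chromen-5(6H)-one (racemic), via lithium enolate 16 (not isolated)
Conditions: LDA (commercial solution), THF, −78 °C; PhSeCl, −78 °C
Reagents that add atoms: benzeneselenenyl chloride, Cl[Se]c1ccccc1; lithium diisopropylamide, [Li+].CC(C)[N-]C(C)C (lithium of 16 only)
Why: Kinetic deprotonation of the vinylogous ester at the α′ carbon (Stork–Danheiser-type enolate) and electrophilic selenenylation; the new stereocenter is of no consequence because it is destroyed in the next step.

**Step 8**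
Reactants: 17 2,2-dimethyl-6-(phenylselanyl)-7,8-dihydro-2H-chromen-5(6H)-one
Product: 20 2,2-dimethyl-2H-chromen-5-ol, via selenoxide 18 (not isolated), via dienone 19 (not isolated)
Conditions: 30% aq H2O2, pyridine, CH2Cl2, 0 °C to rt
Reagents that add atoms: hydrogen peroxide, OO (oxygen of 18 only)
Why: Selenoxide syn-elimination gives the cross-conjugated dienone, which tautomerises at once to the phenol (aromatisation of ring B), while H2O2 alone does not epoxidise the ring D alkene.

**Step 9**
Reactants: 20 2,2-dimethyl-2H-chromen-5-ol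
Product: 21 5-(methoxymethoxy)-2,2-dimethyl-2H-chromene
Conditions: MOMCl, K2CO3, acetone, reflux
Reagents that add atoms: chloromethyl methyl ether, COCCl
Why: Williamson-type acetal protection of the phenol; the OMOM group is small enough to sit beside the future coupling site and serves as the directing group of the next step.

**Step 10**
Reactants: 21 5-(methoxymethoxy)-2,2-dimethyl-2H-chromene
Product: 23 6-iodo-5-(methoxymethoxy)-2,2-dimethyl-2H-chromene, via aryllithium 22 (not isolated)
Conditions: n-BuLi, TMEDA, Et2O, 0 °C to rt; I2, THF, −78 °C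
Reagents that add atoms: iodine, II; n-butyllithium, [Li]CCCC (lithium of 22 only)
Why: Directed ortho-metalation: OMOM, the stronger director, has only one free ortho position (C6, the future C1′), and iodinolysis of the aryllithium is fast at low temperature so the ring D alkene is not touched.

**Step 11**
Reactants: 11 7-(methoxymethoxy)-8-(3-methylbut-2-enyl)-2H-chromene; 23 6-iodo-5-(methoxymethoxy)-2,2-dimethyl-2H-chromene
Product: 24 (3S)-7-(methoxymethoxy)-3-[5-(methoxymethoxy)-2,2-dimethyl-2H-chromen-6-yl]-8-(3-methylbut-2-enyl)chroman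
Conditions: 11 (1.5 equiv), Pd2(dba)3·CHCl3 (2.5 mol %), SEGPHOS (6 mol %, the antipode that gives (3S)-24), HCO2Na (2 equiv, added slowly in ethylene glycol), 1,4-dioxane–ethylene glycol, degassed, 60 °C
Reagents that add atoms: none
Why: Proposed new method: oxidative addition of zerovalent palladium into the C–I bond of 23, release of iodide into the protic medium and syn migratory insertion of the C3=C4 bond of 11 put the aryl group on C3 and palladium on benzylic C4 (η3-benzyl with ring A); the only β-hydrogen, H3, then lies anti to palladium and ring C forbids the rotation that would bring it syn, so β-hydride elimination is shut off and formate binding, loss of CO2 and C–H reductive elimination turn C4–Pd into C4–H. The closest known reaction types are the racemic Heck oxyarylation of 2H-chromenes with 2-iodophenols, which shows the same C3-aryl/C4-palladium regiochemistry, and the enantioselective reductive Heck hydroarylation of norbornenes and of tethered alkenes with formate; the enantioselective intermolecular case on a 2H-chromene is the new element. No ring is closed in this step. The C3 stereocenter is set in the irreversible insertion by the C2-symmetric bisphosphine, which stays bound through both phosphorus atoms on the cationic square-planar arylpalladium complex and should admit the flat chromene only with the Re face of C3 towards the aryl group; C4 ends as CH2, so C3 (S) is the only record of the event. Site selectivity among the three alkenes is needed and is secured by the substrates: the prenyl alkene is trisubstituted, the ring D alkene would have to accept the aryl group next to the CMe2 carbon, and only C3=C4 of 11 is an unhindered cis-disubstituted styrene. Direct reduction of the arylpalladium species by formate is held back by the chelating ligand (no free cis site for decarboxylation), by the excess of 11 and by slow addition of the formate.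

**Step 12**
Reactants: 24 (3S)-7-(methoxymethoxy)-3-[5-(methoxymethoxy)-2,2-dimethyl-2H-chromen-6-yl]-8-(3-methylbut-2-enyl)chroman
Product: 25 (3S)-3-(5-hydroxy-2,2-dimethyl-2H-chromen-6-yl)-8-(3-methylbut-2-enyl)chroman-7-ol (target)
Conditions: conc. HCl (catalytic), MeOH, rt to 40 °C
Reagents that add atoms: none
Why: Acid-catalysed acetal exchange with methanol (standard MOM cleavage, precedented on prenylated phenols and dimethylchromenes under mild conditions) frees both phenols, and C3, which bears no acidifying group, keeps its configuration.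

**Compound list**
1 | resorcinol | Oc1cccc(O)c1 | starting material
2 | 1,3-bis(methoxymethoxy)benzene | COCOc1cccc(OCOC)c1 | intermediate
3 | [2,6-bis(methoxymethoxy)phenyl]lithium (not isolated) | [Li]c1c(OCOC)cccc1OCOC | intermediate
4 | 1,3-bis(methoxymethoxy)-2-(3-methylbut-2-enyl)benzene | COCOc1cccc(OCOC)c1CC=C(C)C | intermediate
5 | [2,4-bis(methoxymethoxy)-3-(3-methylbut-2-enyl)phenyl]lithium (not isolated) | [Li]c1ccc(OCOC)c(CC=C(C)C)c1OCOC | intermediate
6 | 2,4-bis(methoxymethoxy)-3-(3-methylbut-2-enyl)benzaldehyde | O=Cc1ccc(OCOC)c(CC=C(C)C)c1OCOC | intermediate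
7 | bromomagnesium 2-formyl-5-(methoxymethoxy)-6-(3-methylbut-2-enyl)phenoxide (not isolated) | Br[Mg]Oc1c(C=O)ccc(OCOC)c1CC=C(C)C | intermediate
8 | 2-hydroxy-4-(methoxymethoxy)-3-(3-methylbut-2-enyl)benzaldehyde | O=Cc1ccc(OCOC)c(CC=C(C)C)c1O | intermediate
9 | sodium 2-formyl-5-(methoxymethoxy)-6-(3-methylbut-2-enyl)phenoxide (not isolated) | [Na+].[O-]c1c(C=O)ccc(OCOC)c1CC=C(C)C | intermediate
10 | 4-(methoxymethoxy)-3-(3-methylbut-2-enyl)-2-[2-(triphenyl-λ5-phosphanylidene)ethoxy]benzaldehyde (ylide, not isolated) | O=Cc1ccc(OCOC)c(CC=C(C)C)c1OCC=P(c1ccccc1)(c1ccccc1)c1ccccc1 | intermediate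
11 | 7-(methoxymethoxy)-8-(3-methylbut-2-enyl)-2H-chromene | CC(C)=CCc1c(OCOC)ccc2c1OCC=C2 | intermediate
12 | cyclohexane-1,3-dione | O=C1CCCC(=O)C1 | starting material
13 | 3-methylbut-2-enal | CC(C)=CC=O | starting material
14 | 2-(3-methylbut-2-enylidene)cyclohexane-1,3-dione (not isolated) | CC(C)=CC=C1C(=O)CCCC1=O | intermediate
15 | 2,2-dimethyl-7,8-dihydro-2H-chromen-5(6H)-one | CC1(C)C=CC2=C(O1)CCCC2=O | intermediate
16 | lithium 2,2-dimethyl-7,8-dihydro-2H-chromen-5-olate (α′ enolate, not isolated) | CC1(C)C=CC2=C(O1)CCC=C2O[Li] | intermediate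
17 | 2,2-dimethyl-6-(phenylselanyl)-7,8-dihydro-2H-chromen-5(6H)-one (racemic) | CC1(C)C=CC2=C(O1)CCC([Se]c1ccccc1)C2=O | intermediate
18 | 2,2-dimethyl-6-(phenylseleninyl)-7,8-dihydro-2H-chromen-5(6H)-one (not isolated) | CC1(C)C=CC2=C(O1)CCC([Se](=O)c1ccccc1)C2=O | intermediate
19 | 2,2-dimethyl-2H-chromen-5(8H)-one (not isolated) | CC1(C)C=CC2=C(O1)CC=CC2=O | intermediate
20 | 2,2-dimethyl-2H-chromen-5-ol | CC1(C)C=Cc2c(O)cccc2O1 | intermediate
21 | 5-(methoxymethoxy)-2,2-dimethyl-2H-chromene | CC1(C)C=Cc2c(OCOC)cccc2O1 | intermediate
22 | [5-(methoxymethoxy)-2,2-dimethyl-2H-chromen-6-yl]lithium (not isolated) | CC1(C)C=Cc2c(OCOC)c([Li])ccc2O1 | intermediate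
23 | 6-iodo-5-(methoxymethoxy)-2,2-dimethyl-2H-chromene | CC1(C)C=Cc2c(OCOC)c(I)ccc2O1 | intermediate
24 | (3S)-7-(methoxymethoxy)-3-[5-(methoxymethoxy)-2,2-dimethyl-2H-chromen-6-yl]-8-(3-methylbut-2-enyl)chroman | CC(C)=CCc1c(OCOC)ccc2c1OC[C@H](c1ccc3c(c1OCOC)C=CC(C)(C)O3)C2 | intermediate
25 | (3S)-3-(5-hydroxy-2,2-dimethyl-2H-chromen-6-yl)-8-(3-methylbut-2-enyl)chroman-7-ol | CC(C)=CCc1c(O)ccc2c1OC[C@H](c1ccc3c(c1O)C=CC(C)(C)O3)C2 | target

**Total step count:** 12
**Longest linear sequence:** 7 steps (steps 1–5, 11, 12, or equally steps 6–10, 11, 12)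

**Steps most likely to fail**

1. **Step 11 (bears the label).**
 What may go wrong:
 - Formate may reduce the arylpalladium species before the hindered insertion takes place.
 - The insertion may transfer the aryl group to C4 instead of C3.
 - The ligand may discriminate poorly between the two faces of the flat chromene.

 The fallback uses known chemistry, forms the same C3–C1′ bond, sets out from 8 and 23, and comes back at 24. Compound 8 is treated with vinylmagnesium bromide (2.2 equiv, THF, 0 °C) to give the allylic alcohol 2-(1-hydroxyprop-2-en-1-yl)-5-(methoxymethoxy)-6-(3-methylbut-2-enyl)phenol F1. MnO2 (CH2Cl2) oxidises it to the aryl vinyl ketone 1-[2-hydroxy-4-(methoxymethoxy)-3-(3-methylbut-2-enyl)phenyl]prop-2-en-1-one F2, which closes on exposure to Et3N by oxa-Michael addition to 7-(methoxymethoxy)-8-(3-methylbut-2-enyl)chroman-4-one F3. Palladium-catalysed ketone α-arylation of F3 with 23 (Pd2(dba)3, P(t-Bu)3·HBF4, K3PO4, toluene, 90 °C) gives the racemic isoflavanone 7-(methoxymethoxy)-3-[5-(methoxymethoxy)-2,2-dimethyl-2H-chromen-6-yl]-8-(3-methylbut-2-enyl)chroman-4-one F4. Asymmetric transfer hydrogenation with dynamic kinetic resolution follows (RuCl(p-cymene)[(S,S)-TsDPEN], HCO2H–Et3N, EtOAc, rt). Here C3 epimerises through the enol faster than the ketone is reduced, so the step should give the cis alcohol (3S,4S)-7-(methoxymethoxy)-3-[5-(methoxymethoxy)-2,2-dimethyl-2H-chromen-6-yl]-8-(3-methylbut-2-enyl)chroman-4-ol F5. NaH, CS2 and MeI convert it into the xanthate O-[(3S,4S)-7-(methoxymethoxy)-3-[5-(methoxymethoxy)-2,2-dimethyl-2H-chromen-6-yl]-8-(3-methylbut-2-enyl)chroman-4-yl] S-methyl dithiocarbonate F6. Barton–McCombie reduction (Bu3SnH, AIBN, toluene, 80 °C) then removes the C4 oxygen under neutral conditions, where the 2′-OMOM oxygen cannot capture a C4 cation, and reaches 24.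

2. **Step 4.**
 What may go wrong: the site selectivity may be poor, with loss of both acetals or slow, incomplete cleavage of the chelated one.
 The fallback sets out from 6 and comes back at 8. Both acetals are removed (catalytic HCl, MeOH, rt) to give 2,4-dihydroxy-3-(3-methylbut-2-enyl)benzaldehyde F7. The 4-OH alone is then protected again (MOMCl 1.05 equiv, K2CO3, acetone, rt), because the 2-OH is held in the hydrogen bond to the formyl group and stays unreactive.

3. **Step 12.**
 What may go wrong: acid may induce ring closure of the freed 7-OH onto the prenyl alkene, or addition of methanol to the ring D alkene, before both acetals are gone.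
 The fallback sets out from 24 and comes back at 25. The acetals are exchanged for silyl ethers without free Brønsted acid (TMSOTf, 2,2′-bipyridyl, MeCN, 0 °C to rt). This gives the bis(trimethylsilyl) ether (3S)-3-[2,2-dimethyl-5-(trimethylsilyloxy)-2H-chromen-6-yl]-8-(3-methylbut-2-enyl)-7-(trimethylsilyloxy)chroman F8, which is hydrolysed with water at neutral pH to 25.

**Further compounds**
F1 | step 11 | 2-(1-hydroxyprop-2-en-1-yl)-5-(methoxymethoxy)-6-(3-methylbut-2-enyl)phenol (racemic) | C=CC(O)c1ccc(OCOC)c(CC=C(C)C)c1O
F2 | step 11 | 1-[2-hydroxy-4-(methoxymethoxy)-3-(3-methylbut-2-enyl)phenyl]prop-2-en-1-one | C=CC(=O)c1ccc(OCOC)c(CC=C(C)C)c1O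
F3 | step 11 | 7-(methoxymethoxy)-8-(3-methylbut-2-enyl)chroman-4-one | CC(C)=CCc1c(OCOC)ccc2c1OCCC2=O
F4 | step 11 | 7-(methoxymethoxy)-3-[5-(methoxymethoxy)-2,2-dimethyl-2H-chromen-6-yl]-8-(3-methylbut-2-enyl)chroman-4-one (racemic) | CC(C)=CCc1c(OCOC)ccc2c1OCC(c1ccc3c(c1OCOC)C=CC(C)(C)O3)C2=O
F5 | step 11 | (3S,4S)-7-(methoxymethoxy)-3-[5-(methoxymethoxy)-2,2-dimethyl-2H-chromen-6-yl]-8-(3-methylbut-2-enyl)chroman-4-ol | CC(C)=CCc1c(OCOC)ccc2c1OC[C@H](c1ccc3c(c1OCOC)C=CC(C)(C)O3)[C@@H]2O
F6 | step 11 | O-[(3S,4S)-7-(methoxymethoxy)-3-[5-(methoxymethoxy)-2,2-dimethyl-2H-chromen-6-yl]-8-(3-methylbut-2-enyl)chroman-4-yl] S-methyl dithiocarbonate | CC(C)=CCc1c(OCOC)ccc2c1OC[C@H](c1ccc3c(c1OCOC)C=CC(C)(C)O3)[C@@H]2OC(=S)SC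
F7 | step 4 | 2,4-dihydroxy-3-(3-methylbut-2-enyl)benzaldehyde | O=Cc1ccc(O)c(CC=C(C)C)c1O
F8 | step 12 | (3S)-3-[2,2-dimethyl-5-(trimethylsilyloxy)-2H-chromen-6-yl]-8-(3-methylbut-2-enyl)-7-(trimethylsilyloxy)chroman | CC(C)=CCc1c(O[Si](C)(C)C)ccc2c1OC[C@H](c1ccc3c(c1O[Si](C)(C)C)C=CC(C)(C)O3)C2
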